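# Proposed synthesis of (1S,2S,3R)-2,3,7-trihydroxy-3-(hydroxymethyl)-6-methoxy-1-(3,4,5-trihydroxyphenyl)tetralin-2-carboxylic acid (CNP0174537.1)

## Analysis of the target

The target is a 1-aryltetralin (cyclolignan) acid. Ring A is a guaiacol (6-OMe, 7-OH) and ring C (C1–C4, C4a, C8a) carries all three stereocentres; a pyrogallol ring sits on C1. C1 (S) is a diarylmethine, C2 (S) is fully substituted (OH, CO2H) and C3 (R) is fully substituted (OH, CH2OH); C4 is a plain benzylic CH2. On ring C the aryl group, the C2–OH and the C3–CH2OH lie on one face, and the C1–H, the CO2H and the C3–OH on the other. The three carbon substituents are therefore all-trans (all equatorial in one half-chair) and the 2,3-diol is trans-diaxial. Sensitive groups are the air-sensitive pyrogallol and guaiacol, and the α,β-dihydroxy acid with two tertiary carbinols, which can undergo retro-aldol cleavage. The hard points are the bond between the two fully substituted carbons C2 and C3, and the C2–OH, which is cis to the C1 aryl group, so that an oxidant approaching a preformed ring from the open face would give the wrong C2 epimer. C1 cannot be controlled by acyclic induction because its two aryl groups are alike. Two features invite the plan. C1(aryl)–C2(CO2H)–C3(OH) is the retron of a conjugate arylation followed by an aldol addition of the resulting enolate onto a C3 ketone held by ring A. The cis pair C2–CO2H / C3–OH is a β-hydroxy acid that can be tied into a β-lactone.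

## Retrosynthetic reasoning

18 to 17: all four phenols and the primary alcohol are carried as benzyl ethers, so the last step is one neutral hydrogenolysis. This keeps the pyrogallol masked until the end.

17 to 16 to 14: the C2–O bond is cut. In 14 the C2 carboxyl is tied to the C3 oxygen as a cis-fused β-lactone. Its enolate carbon is the ring-fusion atom, so an oxygen electrophile can only end up on the face that keeps the four-membered ring cis-fused, which is the hindered face next to the C1 aryl group. Lactone hydrolysis by acyl–oxygen cleavage then releases 17 without touching C3.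

14 to 13 to 12: the lactone comes from the β-hydroxy acid 13, which is the saponified ester 12. The cis relation of CO2R and C3–OH in 12 is what makes the lactone possible.

12 to 7 + 10 (key disconnection): two bonds of ring C are cut at once, C1–aryl and C2–C3. This leaves the achiral enoate–ketone 7 and the boronic acid 10. Forward, a chiral rhodium(I) catalyst must add the aryl group of 10 to C1 of 7 enantioselectively, and the rhodium enolate 11 must close ring C onto the ketone before it is protonated. The cut is made here because it is the only ring closure in which C2 and C3 are formed together under the control of C1, and because it gives the carboxyl carbon and the C3 oxygen cis.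

7 to 5 + 6: a Wittig olefination of the aldehyde of 5 with the stabilised ylide 6; the ketone of 5 is left alone.

5 to 3 to 1 + 2: the 2-oxopropyl chain of 5 is the hydrate of an ortho-alkynyl benzaldehyde. In 3 the aldehyde oxygen steers hydration to the distal alkyne carbon through lactol 4. 3 is the Sonogashira product of bromide 1 and alkyne 2. In 1 the aldehyde carbon (future C1) is para to OMe and the bromide (future C4a) is para to OBn, as ring A of 18 requires.

10 to 8: bromine–lithium exchange (9) and borylation.

## Alternatives that were turned down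

Alternative 1: the textbook cut, C1–C8a, by a cationic Friedel–Crafts closure. Forward key step: Lewis-acid epoxy-arene cyclisation of the glycidic ester A1 onto the position para to OMe, giving the 2-hydroxy-3-oxo ester A2 with inversion at C1. Turned down because A2 still lacks C3. The hydroxymethyl carbon would have to be added to a hindered α-hydroxy-β-keto ester that is prone to retro-Claisen and α-ketol shifts. In either half-chair one face of the C3 carbonyl is flanked by an axial group, so the facial outcome is not secured by structure. Enantiocontrol would rest on an asymmetric epoxidation of a geometrically labile alkylidene β-keto ester. Each stereocentre would be made in a separate step.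

Alternative 2: cut C2–C3 as acyl anion plus ketone. Forward key step: NHC-catalysed intramolecular crossed benzoin of the aldehyde–α-keto ester A3, with dynamic kinetic resolution of the enolisable C1, again giving A2. Turned down because the absolute configuration would depend on a dynamic resolution of a diarylmethine next to a keto ester, in a cyclisation whose C1/C2 preference cannot be predicted from structure. A3 carries an arylacetaldehyde and an enol-prone diarylpyruvate in one molecule. The route converges on A2, with the same unsolved C3 problem as Alternative 1.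

Alternative 3: cut both C–O bonds at C2 and C3. Forward key step: anti-dihydroxylation of the tetrasubstituted olefin A4 by epoxidation and hydrolytic opening. Turned down on mechanism. A peracid attacks anti to the C1 aryl group and gives A5. Water then opens A5 at C3, the carbon remote from the ester that can bear positive charge, with inversion. This places the C2–OH trans to the aryl group and the C3–OH cis to it, so both carbinol centres come out opposite to 18. The correct isomer would need epoxidation on the aryl face or an SN2 displacement at the quaternary α-carbon, and neither can be defended. The olefin is also electron-poor and tetrasubstituted.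

Key step: step 5

Remark (assumption): 1 and 8 are treated as catalogue building blocks; each is otherwise one O-benzylation away from 6-bromoisovanillin or 5-bromopyrogallol. The route requires Re-face arylation of C1; (R)-BINAP is written as the antipode expected to do this by analogy with linear (E)-acceptors, and the enantiomeric ligand is used if the sense proves opposite.

## Route

Step 1
Reactants: 1 5-(benzyloxy)-2-bromo-4-methoxybenzaldehyde; 2 3-(benzyloxy)prop-1-yne
Product: 3 5-(benzyloxy)-2-[3-(benzyloxy)prop-1-yn-1-yl]-4-methoxybenzaldehyde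
Conditions: PdCl2(PPh3)2 (3 mol%), CuI (5 mol%), Et3N, THF, 60 °C
Reagents that add atoms: none
Why: Sonogashira coupling; the ortho-formyl group activates the otherwise electron-rich aryl bromide towards oxidative addition, and aldehyde and benzyl ethers are inert.

Step 2
Reactants: 3 5-(benzyloxy)-2-[3-(benzyloxy)prop-1-yn-1-yl]-4-methoxybenzaldehyde
Product: 5 5-(benzyloxy)-2-[3-(benzyloxy)-2-oxopropyl]-4-methoxybenzaldehyde, via lactol 4 (not isolated)
Conditions: AgOTf (5 mol%), H2O (10 equiv), 1,4-dioxane, 50 °C; crude product used directly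
Reagents that add atoms: water (O)
Why: Carbonyl-assisted alkyne hydration: 6-endo attack of the aldehyde oxygen on the π-activated alkyne gives an isochromenylium ion, water adds at the former aldehyde carbon to give lactol 4, and ring-chain tautomerism places the ketone on the distal alkyne carbon. Unassisted hydration would give the aryl ketone instead.

Step 3
Reactants: 5 5-(benzyloxy)-2-[3-(benzyloxy)-2-oxopropyl]-4-methoxybenzaldehyde; 6 methyl (triphenyl-λ5-phosphanylidene)acetate
Product: 7 methyl (2E)-3-{5-(benzyloxy)-2-[3-(benzyloxy)-2-oxopropyl]-4-methoxyphenyl}prop-2-enoate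
Conditions: 6 (1.2 equiv), CH2Cl2, rt to 40 °C
Reagents that add atoms: none
Why: Wittig olefination with a stabilised ylide is E-selective and aldehyde-selective, and its neutral conditions avoid base-induced aldol condensation of the 1,5-dicarbonyl compound to a naphthol.

Step 4
Reactants: 8 1,2,3-tris(benzyloxy)-5-bromobenzene
Product: 10 [3,4,5-tris(benzyloxy)phenyl]boronic acid, via aryllithium 9 (not isolated)
Conditions: n-BuLi (1.1 equiv), THF, −78 °C; B(OiPr)3, −78 °C to rt; 1 M HCl, 0 °C
Reagents that add atoms: triisopropyl borate (CC(C)OB(OC(C)C)OC(C)C); water (O)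
Why: Bromine–lithium exchange, borate trapping and hydrolysis; the exchange is faster than ortho-lithiation or benzylic deprotonation at −78 °C.

Step 5
Reactants: 7 methyl (2E)-3-{5-(benzyloxy)-2-[3-(benzyloxy)-2-oxopropyl]-4-methoxyphenyl}prop-2-enoate; 10 [3,4,5-tris(benzyloxy)phenyl]boronic acid
Product: 12 methyl (1S,2R,3S)-7-(benzyloxy)-3-[(benzyloxy)methyl]-3-hydroxy-6-methoxy-1-[3,4,5-tris(benzyloxy)phenyl]-1,2,3,4-tetrahydronaphthalene-2-carboxylate, via rhodium enolate 11 (not isolated)
Conditions: [Rh(OH)((R)-binap)]2 (3 mol%), 10 (2.5 equiv), H2O (5 equiv), 1,4-dioxane, 60 °C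
Reagents that add atoms: none
Why: Transmetalation of 10 to the hydroxo-rhodium(I)–BINAP complex and enantio-determining carborhodation of the (E)-enoate put the aryl group on the Re face of C1 and give the O-bound rhodium enolate 11; the closest known reaction type is the Rh-catalysed asymmetric conjugate arylation of enones run in tandem with aldol cyclisation onto a tethered ketone. With only a few equivalents of water present, 11 should add to the ketone six atoms away faster than it is protonated, closing ring C in a 6-(enolexo)-exo-trig aldol. C1 is set by the ligand. C2 follows from allylic strain in 11: the C1–H lies in the enolate plane, so the tether closes on the face anti to the new aryl group and aryl and CO2Me end up trans and both equatorial. C3 follows from the rhodium-bridged chair transition state, which holds the new C3–O cis to the ester and leaves CH2OBn equatorial. The step needs chemoselectivity for the enoate over the ketone, which is expected because aryl-rhodium species add to ketones far more slowly. It also needs the absence of strong base so that the ketone does not enolise into a Michael cyclisation; the base-free hydroxo complex secures this. Hydrolysis of the rhodium aldolate returns the hydroxo complex, and 12 already has the configuration of 18 at C1 and C3 and the carboxyl carbon on the correct face of C2.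

Step 6
Reactants: 12 methyl (1S,2R,3S)-7-(benzyloxy)-3-[(benzyloxy)methyl]-3-hydroxy-6-methoxy-1-[3,4,5-tris(benzyloxy)phenyl]-1,2,3,4-tetrahydronaphthalene-2-carboxylate
Product: 13 (1S,2R,3S)-7-(benzyloxy)-3-[(benzyloxy)methyl]-3-hydroxy-6-methoxy-1-[3,4,5-tris(benzyloxy)phenyl]-1,2,3,4-tetrahydronaphthalene-2-carboxylic acid
Conditions: LiOH·H2O (3 equiv), THF/MeOH/H2O (3:1:1), rt; 1 M HCl to pH 3
Reagents that add atoms: lithium hydroxide ([Li+].[OH-])
Why: Saponification; the equatorial ester is the thermodynamic C2 epimer, so reversible enolisation cannot change it, and mild temperature keeps retro-aldol cleavage of the tertiary aldol slow.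

Step 7
Reactants: 13 (1S,2R,3S)-7-(benzyloxy)-3-[(benzyloxy)methyl]-3-hydroxy-6-methoxy-1-[3,4,5-tris(benzyloxy)phenyl]-1,2,3,4-tetrahydronaphthalene-2-carboxylic acid
Product: 14 (1S,2R,3S)-7-(benzyloxy)-3-[(benzyloxy)methyl]-3-hydroxy-6-methoxy-1-[3,4,5-tris(benzyloxy)phenyl]-1,2,3,4-tetrahydronaphthalene-2-carboxylic acid 2,3-β-lactone (cis-fused oxetan-2-one; tetralin numbering)
Conditions: BOPCl (1.5 equiv), Et3N (3 equiv), CH2Cl2, 0 °C to rt
Reagents that add atoms: none
Why: β-Lactonisation by carboxyl activation and attack of the cis tertiary hydroxyl, a method that tolerates tertiary β-hydroxy acids; no stereocentre is touched.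

Step 8
Reactants: 14 (1S,2R,3S)-7-(benzyloxy)-3-[(benzyloxy)methyl]-3-hydroxy-6-methoxy-1-[3,4,5-tris(benzyloxy)phenyl]-1,2,3,4-tetrahydronaphthalene-2-carboxylic acid 2,3-β-lactone
Product: 16 (1S,2S,3R)-7-(benzyloxy)-3-[(benzyloxy)methyl]-2,3-dihydroxy-6-methoxy-1-[3,4,5-tris(benzyloxy)phenyl]-1,2,3,4-tetrahydronaphthalene-2-carboxylic acid 2,3-β-lactone (lactone O on C3; free OH on C2), via lithium enolate 15 (not isolated)
Conditions: LDA (1.2 equiv), THF, −78 °C; 2-(phenylsulfonyl)-3-phenyloxaziridine (1.5 equiv), −78 °C; AcOH quench at −78 °C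
Reagents that add atoms: 2-(phenylsulfonyl)-3-phenyloxaziridine (O=S(=O)(c1ccccc1)N1OC1c1ccccc1)
Why: Enolate hydroxylation with a sulfonyloxaziridine on a β-lactone enolate. The enolate carbon is the fusion atom of the four-membered ring, so oxygen should enter on the face that keeps the 4/6 fusion cis, since a trans-fused lactone on the benzo-fused ring would be highly strained; OH therefore replaces H with retention, cis to the aryl group and CH2OBn. β-Lactone enolates resist β-elimination at −78 °C because the C–O bond lies in the nodal plane of the enolate.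

Step 9
Reactants: 16 (1S,2S,3R)-7-(benzyloxy)-3-[(benzyloxy)methyl]-2,3-dihydroxy-6-methoxy-1-[3,4,5-tris(benzyloxy)phenyl]-1,2,3,4-tetrahydronaphthalene-2-carboxylic acid 2,3-β-lactone
Product: 17 (1S,2S,3R)-7-(benzyloxy)-3-[(benzyloxy)methyl]-2,3-dihydroxy-6-methoxy-1-[3,4,5-tris(benzyloxy)phenyl]-1,2,3,4-tetrahydronaphthalene-2-carboxylic acid
Conditions: LiOH (2 equiv), THF/H2O (3:1), 0 °C; cold 1 M HCl to pH 3
Reagents that add atoms: lithium hydroxide ([Li+].[OH-])
Why: Hydroxide opens the strained lactone by acyl–oxygen cleavage; the quaternary C3 cannot undergo alkyl–oxygen substitution, so its configuration is retained.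

Step 10
Reactants: 17 (1S,2S,3R)-7-(benzyloxy)-3-[(benzyloxy)methyl]-2,3-dihydroxy-6-methoxy-1-[3,4,5-tris(benzyloxy)phenyl]-1,2,3,4-tetrahydronaphthalene-2-carboxylic acid
Product: 18 (1S,2S,3R)-2,3,7-trihydroxy-3-(hydroxymethyl)-6-methoxy-1-(3,4,5-trihydroxyphenyl)-1,2,3,4-tetrahydronaphthalene-2-carboxylic acid
Conditions: H2 (1 atm), 10% Pd/C, THF/MeOH (1:1), rt; filtration and concentration under argon
Reagents that add atoms: none
Why: Hydrogenolysis of the five benzyl ethers under neutral conditions; there is no benzylic C–O bond in the skeleton, and the methyl ether, tertiary alcohols and acid are untouched.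

## Compound list

1 | 5-(benzyloxy)-2-bromo-4-methoxybenzaldehyde | COc1cc(Br)c(C=O)cc1OCc1ccccc1 | starting material
2 | 3-(benzyloxy)prop-1-yne | C#CCOCc1ccccc1 | starting material
3 | 5-(benzyloxy)-2-[3-(benzyloxy)prop-1-yn-1-yl]-4-methoxybenzaldehyde | COc1cc(C#CCOCc2ccccc2)c(C=O)cc1OCc1ccccc1 | intermediate
4 | 7-(benzyloxy)-3-[(benzyloxy)methyl]-6-methoxy-1H-isochromen-1-ol (racemic lactol; not isolated) | COc1cc2C=C(COCc3ccccc3)OC(O)c2cc1OCc1ccccc1 | intermediate
5 | 5-(benzyloxy)-2-[3-(benzyloxy)-2-oxopropyl]-4-methoxybenzaldehyde | COc1cc(CC(=O)COCc2ccccc2)c(C=O)cc1OCc1ccccc1 | intermediate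
6 | methyl (triphenyl-λ5-phosphanylidene)acetate | COC(=O)C=P(c1ccccc1)(c1ccccc1)c1ccccc1 | starting material
7 | methyl (2E)-3-{5-(benzyloxy)-2-[3-(benzyloxy)-2-oxopropyl]-4-methoxyphenyl}prop-2-enoate | COC(=O)/C=C/c1cc(OCc2ccccc2)c(OC)cc1CC(=O)COCc1ccccc1 | intermediate
8 | 1,2,3-tris(benzyloxy)-5-bromobenzene | Brc1cc(OCc2ccccc2)c(OCc2ccccc2)c(OCc2ccccc2)c1 | starting material
9 | [3,4,5-tris(benzyloxy)phenyl]lithium (not isolated) | [Li]c1cc(OCc2ccccc2)c(OCc2ccccc2)c(OCc2ccccc2)c1 | intermediate
10 | [3,4,5-tris(benzyloxy)phenyl]boronic acid | OB(O)c1cc(OCc2ccccc2)c(OCc2ccccc2)c(OCc2ccccc2)c1 | intermediate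
11 | rhodium(I) (Z)-O-enolate of methyl (3S)-3-{5-(benzyloxy)-2-[3-(benzyloxy)-2-oxopropyl]-4-methoxyphenyl}-3-[3,4,5-tris(benzyloxy)phenyl]propanoate (ligand omitted; not isolated) | CO/C(O[Rh])=C/[C@@H](c1cc(OCc2ccccc2)c(OCc2ccccc2)c(OCc2ccccc2)c1)c1cc(OCc2ccccc2)c(OC)cc1CC(=O)COCc1ccccc1 | intermediate
12 | methyl (1S,2R,3S)-7-(benzyloxy)-3-[(benzyloxy)methyl]-3-hydroxy-6-methoxy-1-[3,4,5-tris(benzyloxy)phenyl]-1,2,3,4-tetrahydronaphthalene-2-carboxylate | COc1cc2c(cc1OCc1ccccc1)[C@H](c1cc(OCc3ccccc3)c(OCc3ccccc3)c(OCc3ccccc3)c1)[C@@H](C(=O)OC)[C@](O)(COCc1ccccc1)C2 | intermediate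
13 | (1S,2R,3S)-7-(benzyloxy)-3-[(benzyloxy)methyl]-3-hydroxy-6-methoxy-1-[3,4,5-tris(benzyloxy)phenyl]-1,2,3,4-tetrahydronaphthalene-2-carboxylic acid | COc1cc2c(cc1OCc1ccccc1)[C@H](c1cc(OCc3ccccc3)c(OCc3ccccc3)c(OCc3ccccc3)c1)[C@@H](C(=O)O)[C@](O)(COCc1ccccc1)C2 | intermediate
14 | cis-fused β-lactone of 13 (C2 carboxyl closed onto the C3 oxygen; 1S,2R,3S in tetralin numbering) | COc1cc2c(cc1OCc1ccccc1)[C@H](c1cc(OCc3ccccc3)c(OCc3ccccc3)c(OCc3ccccc3)c1)[C@H]1C(=O)O[C@@]1(COCc1ccccc1)C2 | intermediate
15 | lithium enolate of β-lactone 14 (not isolated) | COc1cc2c(cc1OCc1ccccc1)[C@H](c1cc(OCc3ccccc3)c(OCc3ccccc3)c(OCc3ccccc3)c1)C1=C(O[Li])O[C@@]1(COCc1ccccc1)C2 | intermediate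
16 | α-hydroxy β-lactone: 2-hydroxy derivative of 14 (1S,2S,3R in tetralin numbering; OH on C2 cis to the C1 aryl group) | COc1cc2c(cc1OCc1ccccc1)[C@H](c1cc(OCc3ccccc3)c(OCc3ccccc3)c(OCc3ccccc3)c1)[C@@]1(O)C(=O)O[C@@]1(COCc1ccccc1)C2 | intermediate
17 | (1S,2S,3R)-7-(benzyloxy)-3-[(benzyloxy)methyl]-2,3-dihydroxy-6-methoxy-1-[3,4,5-tris(benzyloxy)phenyl]-1,2,3,4-tetrahydronaphthalene-2-carboxylic acid | COc1cc2c(cc1OCc1ccccc1)[C@H](c1cc(OCc3ccccc3)c(OCc3ccccc3)c(OCc3ccccc3)c1)[C@@](O)(C(=O)O)[C@](O)(COCc1ccccc1)C2 | intermediate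
18 | (1S,2S,3R)-2,3,7-trihydroxy-3-(hydroxymethyl)-6-methoxy-1-(3,4,5-trihydroxyphenyl)-1,2,3,4-tetrahydronaphthalene-2-carboxylic acid | COc1cc2c(cc1O)[C@H](c1cc(O)c(O)c(O)c1)[C@@](O)(C(=O)O)[C@](O)(CO)C2 | target

## Step count and risk

Total step count: 10. Longest linear sequence: 9 steps (steps 1, 2, 3, 5, 6, 7, 8, 9, 10); step 4 is a one-step side branch.

Step 5 (key step). The tandem sequence is documented for enone–ketones, and here the acceptor is an enoate. The most likely failure is therefore protonation of the rhodium enolate by water before it reaches the ketone, so that only conjugate arylation takes place. A second risk is retro-aldol equilibration at the rhodium aldolate stage. Fallback: set out from 7 and 10 and run the arylation as a plain asymmetric conjugate addition in dioxane/water 10:1 with the same catalyst. This gives methyl (3S)-3-{5-(benzyloxy)-2-[3-(benzyloxy)-2-oxopropyl]-4-methoxyphenyl}-3-[3,4,5-tris(benzyloxy)phenyl]propanoate F1. Saponify it (LiOH, THF/H2O) to the keto acid (3S)-3-{5-(benzyloxy)-2-[3-(benzyloxy)-2-oxopropyl]-4-methoxyphenyl}-3-[3,4,5-tris(benzyloxy)phenyl]propanoic acid F2. Close ring C by a nucleophile-catalysed aldol-lactonisation of the keto acid (2-chloro-1-methylpyridinium iodide, 4-pyrrolidinopyridine, iPr2NEt, CH2Cl2). There the acyl-ammonium enolate is formed selectively in the presence of the more acidic ketone, and the same allylic-strain and chair arguments apply. This fallback comes back to the route at 14.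

Step 8. Two things may go wrong. The hydroxylation may take place on the ring face that is sterically more open and force a trans ring fusion, giving poor facial selectivity. Alternatively, deprotonation of the hindered ring-fusion C–H may be slow enough for amide attack on the lactone carbonyl or β-elimination of the enolate to compete. Fallback: replace the ring-fusion lock by steric shielding. Set out from 12 and silylate the axial tertiary hydroxyl (Et3SiOTf, 2,6-lutidine) to methyl (1S,2R,3S)-7-(benzyloxy)-3-[(benzyloxy)methyl]-6-methoxy-3-[(triethylsilyl)oxy]-1-[3,4,5-tris(benzyloxy)phenyl]-1,2,3,4-tetrahydronaphthalene-2-carboxylate F3. Hydroxylate the ester enolate (LDA, then the same oxaziridine) on the face opposite the axial silyloxy group to methyl (1S,2S,3R)-7-(benzyloxy)-3-[(benzyloxy)methyl]-2-hydroxy-6-methoxy-3-[(triethylsilyl)oxy]-1-[3,4,5-tris(benzyloxy)phenyl]-1,2,3,4-tetrahydronaphthalene-2-carboxylate F4. Remove the silyl group (TBAF) to methyl (1S,2S,3R)-7-(benzyloxy)-3-[(benzyloxy)methyl]-2,3-dihydroxy-6-methoxy-1-[3,4,5-tris(benzyloxy)phenyl]-1,2,3,4-tetrahydronaphthalene-2-carboxylate F5, and saponify. The face preference of this open ester enolate is itself not secured by structure, so it is a second attempt and not a sure repair. It comes back to the route at 17.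

Step 2. Cyclisation of the aldehyde oxygen may go 5-exo instead of 6-endo, which leads to the aryl ketone regioisomer. The 1,5-dicarbonyl product may also condense to a 2-naphthol under the Lewis-acidic conditions. Fallback: build the chain by epoxide opening instead of alkyne hydration. Set out from 1 and protect the aldehyde (ethylene glycol, TsOH, toluene, Dean–Stark) as 2-[5-(benzyloxy)-2-bromo-4-methoxyphenyl]-1,3-dioxolane F6. After bromine–lithium exchange (n-BuLi, −78 °C), open benzyl glycidyl ether at its terminal carbon (BF3·OEt2) to give 1-(benzyloxy)-3-[4-(benzyloxy)-2-(1,3-dioxolan-2-yl)-5-methoxyphenyl]propan-2-ol F7. Oxidise it (Dess–Martin periodinane) to 1-(benzyloxy)-3-[4-(benzyloxy)-2-(1,3-dioxolan-2-yl)-5-methoxyphenyl]propan-2-one F8, and release the aldehyde with dilute aqueous acid. This comes back to the route at 5.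

Step 10. Hydrogenolysis of the hindered primary benzyl ether may stall after the phenolic ethers have gone, and the freed pyrogallol may oxidise in air during a prolonged reaction and isolation. Fallback: cleave the ethers by Lewis acid instead of hydrogen. Set out from 17 and treat it with BCl3 and pentamethylbenzene as cation scavenger in CH2Cl2 at −78 °C, followed by a methanol quench. This removes all five benzyl groups while the aryl methyl ether is left, and gives 18 directly.

## Further compounds

F1 | step 5 | methyl (3S)-3-{5-(benzyloxy)-2-[3-(benzyloxy)-2-oxopropyl]-4-methoxyphenyl}-3-[3,4,5-tris(benzyloxy)phenyl]propanoate | COC(=O)C[C@@H](c1cc(OCc2ccccc2)c(OCc2ccccc2)c(OCc2ccccc2)c1)c1cc(OCc2ccccc2)c(OC)cc1CC(=O)COCc1ccccc1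
F2 | step 5 | (3S)-3-{5-(benzyloxy)-2-[3-(benzyloxy)-2-oxopropyl]-4-methoxyphenyl}-3-[3,4,5-tris(benzyloxy)phenyl]propanoic acid | OC(=O)C[C@@H](c1cc(OCc2ccccc2)c(OCc2ccccc2)c(OCc2ccccc2)c1)c1cc(OCc2ccccc2)c(OC)cc1CC(=O)COCc1ccccc1
F3 | step 8 | methyl (1S,2R,3S)-7-(benzyloxy)-3-[(benzyloxy)methyl]-6-methoxy-3-[(triethylsilyl)oxy]-1-[3,4,5-tris(benzyloxy)phenyl]-1,2,3,4-tetrahydronaphthalene-2-carboxylate | COc1cc2c(cc1OCc1ccccc1)[C@H](c1cc(OCc3ccccc3)c(OCc3ccccc3)c(OCc3ccccc3)c1)[C@@H](C(=O)OC)[C@](O[Si](CC)(CC)CC)(COCc1ccccc1)C2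
F4 | step 8 | methyl (1S,2S,3R)-7-(benzyloxy)-3-[(benzyloxy)methyl]-2-hydroxy-6-methoxy-3-[(triethylsilyl)oxy]-1-[3,4,5-tris(benzyloxy)phenyl]-1,2,3,4-tetrahydronaphthalene-2-carboxylate | COc1cc2c(cc1OCc1ccccc1)[C@H](c1cc(OCc3ccccc3)c(OCc3ccccc3)c(OCc3ccccc3)c1)[C@@](O)(C(=O)OC)[C@](O[Si](CC)(CC)CC)(COCc1ccccc1)C2
F5 | step 8 | methyl (1S,2S,3R)-7-(benzyloxy)-3-[(benzyloxy)methyl]-2,3-dihydroxy-6-methoxy-1-[3,4,5-tris(benzyloxy)phenyl]-1,2,3,4-tetrahydronaphthalene-2-carboxylate | COc1cc2c(cc1OCc1ccccc1)[C@H](c1cc(OCc3ccccc3)c(OCc3ccccc3)c(OCc3ccccc3)c1)[C@@](O)(C(=O)OC)[C@](O)(COCc1ccccc1)C2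
F6 | step 2 | 2-[5-(benzyloxy)-2-bromo-4-methoxyphenyl]-1,3-dioxolane | COc1cc(Br)c(C2OCCO2)cc1OCc1ccccc1
F7 | step 2 | 1-(benzyloxy)-3-[4-(benzyloxy)-2-(1,3-dioxolan-2-yl)-5-methoxyphenyl]propan-2-ol (racemic) | COc1cc(CC(O)COCc2ccccc2)c(C2OCCO2)cc1OCc1ccccc1
F8 | step 2 | 1-(benzyloxy)-3-[4-(benzyloxy)-2-(1,3-dioxolan-2-yl)-5-methoxyphenyl]propan-2-one | COc1cc(CC(=O)COCc2ccccc2)c(C2OCCO2)cc1OCc1ccccc1
F0 | step 10 | none | none
A1 | alternative 1 | methyl (2S,3S)-2-{[4-(benzyloxy)-3-methoxyphenyl]acetyl}-3-[3,4,5-tris(benzyloxy)phenyl]oxirane-2-carboxylate | O=C(Cc1ccc(OCc2ccccc2)c(OC)c1)[C@@]1(C(=O)OC)O[C@H]1c1cc(OCc2ccccc2)c(OCc2ccccc2)c(OCc2ccccc2)c1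
A2 | alternative 1 | methyl (1S,2S)-7-(benzyloxy)-2-hydroxy-6-methoxy-3-oxo-1-[3,4,5-tris(benzyloxy)phenyl]-1,2,3,4-tetrahydronaphthalene-2-carboxylate | COc1cc2c(cc1OCc1ccccc1)[C@H](c1cc(OCc3ccccc3)c(OCc3ccccc3)c(OCc3ccccc3)c1)[C@@](O)(C(=O)OC)C(=O)C2
A3 | alternative 2 | methyl 3-[5-(benzyloxy)-4-methoxy-2-(2-oxoethyl)phenyl]-2-oxo-3-[3,4,5-tris(benzyloxy)phenyl]propanoate (configurationally labile at C3; racemate) | COC(=O)C(=O)C(c1cc(OCc2ccccc2)c(OCc2ccccc2)c(OCc2ccccc2)c1)c1cc(OCc2ccccc2)c(OC)cc1CC=O
A4 | alternative 3 | methyl (1S)-7-(benzyloxy)-3-[(benzyloxy)methyl]-6-methoxy-1-[3,4,5-tris(benzyloxy)phenyl]-1,4-dihydronaphthalene-2-carboxylate | COc1cc2c(cc1OCc1ccccc1)[C@H](c1cc(OCc3ccccc3)c(OCc3ccccc3)c(OCc3ccccc3)c1)C(C(=O)OC)=C(COCc1ccccc1)C2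
A5 | alternative 3 | methyl (1S,2R,3R)-7-(benzyloxy)-3-[(benzyloxy)methyl]-2,3-epoxy-6-methoxy-1-[3,4,5-tris(benzyloxy)phenyl]-1,2,3,4-tetrahydronaphthalene-2-carboxylate (oxirane oxygen anti to the C1 aryl group) | COc1cc2c(cc1OCc1ccccc1)[C@H](c1cc(OCc3ccccc3)c(OCc3ccccc3)c(OCc3ccccc3)c1)[C@@]1(C(=O)OC)O[C@@]1(COCc1ccccc1)C2
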